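## Structural features

Schizolaenone C is a (2S)-flavanone: a 2,3-dihydro-4H-chromen-4-one in which ring A is fused to the pyranone ring C through C4a–C8a, and C2 carries the 3,5-dihydroxyphenyl ring B. Ring A is a phloroglucinol with O1 on C8a, free hydroxyls on C5 and C7, an (E)-geranyl chain on C6 between them, and hydrogen only on C8. C2 is the only stereocentre; it is benzylic and β to the C4 carbonyl, so it can be lost by retro-oxa-Michael opening to a chalcone, most easily under base once the ring A phenols are free. The geranyl chain has two trisubstituted alkenes that cyclise onto the flanking phenols or onto each other under acid, and it rules out hydrogenolysis. The real difficulty is constitutional. A route that closes ring C onto a finished ring A must choose between two ortho phenols, and a late C-geranylation must choose between C6 and C8; both choices decide 6- versus 8-geranyl. The feature the plan exploits is that C5, C7 and C8a are at the carbonyl oxidation level and alternate with C4a, C6 and C8, so ring A is the enol form of a poly-β-carbonyl chain. If ring C exists first as a 2-aryl-2,3-dihydropyran-4-one, C8a is already its enol-ether carbon and C4a its nucleophilic α-carbon. Ring A can then be closed last by a Claisen condensation of C4a onto a C5 ester at the end of a C8–C7–C6–C5 chain that carries geranyl on C6.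

## Logic of the disconnections

**14 from 13.** The two aryl O–Si bonds on ring B are cut. Silyl ethers are chosen because buffered fluoride removes them without acid (geranyl) and without free base (C2). The forward step must leave C2 and both alkenes untouched.

**13 from 12 (key disconnection).** The C4a–C5 bond of ring A is cut, which opens the arene to a β-keto ester chain (C8–C7–C6–C5) hanging from C8a of a chiral dihydropyranone. The gain is large: ring A, both ring A hydroxyls and the position of geranyl all come from one acyclic chain, and the C6/C8 question cannot arise because O1 is already bonded to C8a and geranyl sits on the carbon between the two future C–OH carbons. The forward step must be a C-acylation through C4a under conditions that do not ionise C3–H.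

**12 from 6 and 11.** The C7–C8 bond is cut, which separates the chiral heterocycle from an achiral malonyl unit. This makes the route convergent and places the stereocentre and the geranyl chain in different fragments. The forward step requires deprotonation of 6 at the exocyclic methyl group and not at C3, and C-acylation of the resulting extended enolate.

**11 from 10, 9, 7 and 8.** The C6–C1″ bond is cut by returning to a malonate alkylation, followed by removal of one ester methyl group and activation of the acid. The (E)-allylic bromide is attacked by SN2, so the alkene geometry of 8 is carried over unchanged. The forward steps must stop at mono-alkylation and mono-saponification.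

**6 from 2 and 4 (through 5).** The C2–C3 and O1–C8a bonds are cut in the sense of an aldehyde–siloxydiene cyclocondensation. This creates C2 under catalyst control from an achiral aldehyde and delivers ring C with C8 already attached as a methyl group. The forward step must address the Si face of 2.

**4 from 3, and 2 from 1.** An O–Si bond is cut in each case (kinetic enol silylation; phenol protection). Both go back to catalogue compounds.

## Other disconnections considered

Alternative 1: The first plan that comes to mind cuts O1–C2 and the C3–C2 bond at the chalcone stage. Forward, a C-geranylated acetophenone A1 undergoes Claisen–Schmidt condensation with 2 to give chalcone A2, which is closed by an intramolecular oxa-Michael addition, ideally with a chiral catalyst. A2 has two ortho hydroxyls, one flanked by geranyl and one not, so closure can give either constitution unless the phenols are differentiated by extra protecting-group steps. The oxa-Michael addition is also reversible, so the C2 configuration is under thermodynamic threat in the very step that creates it. Direct C-geranylation of the phloroglucinol to reach A1 competes with O- and poly-alkylation. The chosen plan removes all three problems by fixing O1 and C2 before ring A exists.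

Alternative 2: The C2–C1′ bond is cut. Forward, arylboronic acid A4 is added enantioselectively in a 1,4-sense to chromone A3, with a chiral rhodium–diene catalyst or with Pd(OCOCF3)2 and a pyridine–oxazoline ligand (divalent palladium). This sets C2 cleanly in principle. However, A3 has to be built with the same 6- versus 8-geranyl decision taken earlier, at the choice of which phenol closes the pyranone. A 5-alkoxy group also makes the chromone a poor acceptor, and electrophilic divalent palladium is not innocent towards the two trisubstituted alkenes. The step count is higher, and the key step solves only the stereocentre, not the connectivity.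

Alternative 3: The C6–C1″ bond is cut on a finished (S)-flavanone core. Forward, the 5-O-geranyl ether A5 undergoes an aromatic Claisen rearrangement to C6, giving a tertiary, inverted allyl group, followed by a Cope shift. The Cope shift can only move the chain on to C8, para to O5, which gives the regioisomer A6 and not the target. It would also form the trisubstituted alkene through a chair in which methyl and homoprenyl compete, so E/Z control is expected to be poor. An ionic 1,3-shift to C6 on acidic clay would expose the geranyl chain to exactly the acid it does not tolerate. The core would still need its own asymmetric synthesis. The chosen plan installs geranyl by a simple SN2 alkylation on an acyclic malonate and never asks an arene to choose.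

Key step: step 7

Assumptions (remarks on the chemistry): 3 is taken as the catalogue E enol ether; otherwise it is one step from pentane-2,4-dione and trimethyl orthoformate. Compounds 10, 11 and 12 are racemic or epimeric at the malonyl carbon, which is of no consequence because that carbon becomes the aromatic C6.

## Steps

Step 1
Reactants: 1 3,5-dihydroxybenzaldehyde
Product: 2 3,5-bis(triisopropylsilyloxy)benzaldehyde
Conditions: iPr3SiCl (2.4 equiv), imidazole (5 equiv), DMF, 23 °C
Reagents that add atoms: triisopropylsilyl chloride, CC(C)[Si](Cl)(C(C)C)C(C)C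
Why: Standard phenol silylation; the triisopropylsilyl ethers resist the amide and amidine bases used later and are removed at the end by fluoride without acid.

Step 2
Reactants: 3 (E)-4-methoxypent-3-en-2-one
Product: 4 (E)-4-methoxy-2-(trimethylsilyloxy)penta-1,3-diene
Conditions: LiN(iPr)2 (1.1 equiv), THF, −78 °C; Me3SiCl (1.2 equiv), −78 → 0 °C
Reagents that add atoms: chlorotrimethylsilane, C[Si](C)(C)Cl
Why: Kinetic deprotonation of a β-alkoxy enone occurs at the acetyl methyl group (α′), and O-silylation gives the 1-alkoxy-3-silyloxy diene; the enol ether methyl group is not touched at low temperature.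

Step 3
Reactants: 2 3,5-bis(triisopropylsilyloxy)benzaldehyde; 4 (E)-4-methoxy-2-(trimethylsilyloxy)penta-1,3-diene
Product: 6 (S)-2-[3,5-bis(triisopropylsilyloxy)phenyl]-6-methyl-2,3-dihydro-4H-pyran-4-one, via silyl aldol adduct 5 (not isolated)
Conditions: (S)-BINOL (20 mol %), Ti(OiPr)4 (10 mol %), 4 Å MS, CH2Cl2, −20 °C, 4 (1.5 equiv); then CF3CO2H, CH2Cl2, 0 °C
Reagents that add atoms: none
Why: Catalytic asymmetric Mukaiyama aldol addition followed by acid-induced 6-endo oxa-Michael closure and loss of methanol (formal hetero-Diels–Alder reaction). The (S)-BINOL–titanium catalyst is expected, by analogy with its uniform facial preference in allylations and aldol additions of aromatic aldehydes, to deliver the diene terminus to the Si face of 2, which sets C2 as S. The C–O bond of the carbinol is never broken afterwards.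

Step 4
Reactants: 7 dimethyl malonate; 8 geranyl bromide [(2E)-1-bromo-3,7-dimethylocta-2,6-diene]
Product: 9 dimethyl 2-[(2E)-3,7-dimethylocta-2,6-dien-1-yl]malonate
Conditions: NaH (1.0 equiv), 7 (2.0 equiv), THF, 0 → 23 °C; then 8 (1.0 equiv)
Reagents that add atoms: none
Why: Malonate alkylation by SN2 at the primary allylic bromide; excess malonate suppresses dialkylation and the E alkene is not involved.

Step 5
Reactants: 9 dimethyl 2-[(2E)-3,7-dimethylocta-2,6-dien-1-yl]malonate
Product: 10 potassium 2-(methoxycarbonyl)-(4E)-5,9-dimethyldeca-4,8-dienoate (racemic)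
Conditions: KOH (1.0 equiv), MeOH, 0 → 23 °C; evaporate, triturate with Et2O
Reagents that add atoms: potassium hydroxide, [K+].[OH-]
Why: Mono-saponification of a malonic diester; the carboxylate formed deactivates the second ester towards hydroxide, and isolating the salt avoids handling the free acid.

Step 6
Reactants: 10 potassium 2-(methoxycarbonyl)-(4E)-5,9-dimethyldeca-4,8-dienoate (racemic); 6 (S)-2-[3,5-bis(triisopropylsilyloxy)phenyl]-6-methyl-2,3-dihydro-4H-pyran-4-one
Product: 12 methyl (4E)-2-{2-[(6S)-6-[3,5-bis(triisopropylsilyloxy)phenyl]-4-oxo-5,6-dihydro-4H-pyran-2-yl]acetyl}-5,9-dimethyldeca-4,8-dienoate (both epimers at C2 of the chain), via acid chloride 11 (not isolated)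
Conditions: (a) 10, (COCl)2 (1.0 equiv), DMF (cat.), CH2Cl2, 0 °C, evaporate; (b) 6 (2.0 equiv), LiN(SiMe3)2 (2.0 equiv), THF, −78 °C; add 11 (1.0 equiv) in THF, −78 °C; AcOH quench; recover excess 6
Reagents that add atoms: oxalyl chloride, O=C(Cl)C(Cl)=O (supplies the chlorine of 11; nothing from it remains in 12)
Why: C-acylation of an extended lithium enolate. 6-Methyl-2,3-dihydro-4H-pyran-4-ones are lithiated and attacked by carbonyl electrophiles at the exocyclic carbon, which gives the through-conjugated 2-oxydienolate. The second equivalent of dienolate takes up the acidic proton of the β-keto ester formed and returns as 6. The carboxylate salt with oxalyl chloride gives 11 without free HCl, which protects the geranyl alkenes.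

Step 7
Reactants: 12 methyl (4E)-2-{2-[(6S)-6-[3,5-bis(triisopropylsilyloxy)phenyl]-4-oxo-5,6-dihydro-4H-pyran-2-yl]acetyl}-5,9-dimethyldeca-4,8-dienoate
Product: 13 (2S)-2-[3,5-bis(triisopropylsilyloxy)phenyl]-6-[(2E)-3,7-dimethylocta-2,6-dien-1-yl]-5,7-dihydroxy-2,3-dihydro-4H-chromen-4-one
Conditions: DBU (2.5 equiv), MeCN (0.02 M), 23 → 50 °C; then AcOH, aq. NH4Cl
Reagents that add atoms: none
Why: Intramolecular Claisen (Dieckmann-type) condensation in the polyketide sense: DBU removes one of two comparably acidic protons (C6–H of the β-keto ester, or C8–H between the C7 ketone and the vinylogous ester), and the C8 anion, delocalised through C8a=C4a onto O4, attacks the C5 ester carbonyl through C4a. The closest known reaction type is the Claisen cyclisation of 3,5,7-tricarbonyl esters to acylphloroglucinols, here with the C8a carbonyl locked as the enol ether of ring C. Ring A closes in a 6-(enolexo)-exo-trig mode; loss of methoxide and two tautomerisations (the hydrogens of C4a and C6 move to O5 and O7) give the arene and make the step irreversible. No stereocentre is created: C2 is carried through because DBU ionises only the doubly activated C–H bonds and not C3–H, and the epimeric chain carbon of 12 becomes aromatic C6. The selectivity needed is constitutional, and the substrate secures it. O1 is already an ether, so no pyrone or isomeric chromanone can form. The aldol mode (C6 onto C4) would need a bridgehead alkene, and attack of the ester by C8 itself would need a four-membered ring. Geranyl lies between C5 and C7 by construction. The non-coordinating amidinium counter-ion is chosen so that the mono-anion is not held as the unreactive chelated β-keto ester enolate.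

Step 8
Reactants: 13 (2S)-2-[3,5-bis(triisopropylsilyloxy)phenyl]-6-[(2E)-3,7-dimethylocta-2,6-dien-1-yl]-5,7-dihydroxy-2,3-dihydro-4H-chromen-4-one
Product: 14 schizolaenone C, (2S)-2-(3,5-dihydroxyphenyl)-6-[(2E)-3,7-dimethylocta-2,6-dien-1-yl]-5,7-dihydroxy-2,3-dihydro-4H-chromen-4-one
Conditions: Bu4NF (2.4 equiv), AcOH (2.4 equiv), THF, 0 °C
Reagents that add atoms: none
Why: Fluoride cleavage of aryl silyl ethers; buffering with acetic acid keeps the phenols protonated so that the flavanone is not opened to the chalcone, and the medium is never acidic enough to cyclise the geranyl chain.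

## Compound list

1 | 3,5-dihydroxybenzaldehyde | O=Cc1cc(O)cc(O)c1 | starting material
2 | 3,5-bis(triisopropylsilyloxy)benzaldehyde | O=Cc1cc(O[Si](C(C)C)(C(C)C)C(C)C)cc(O[Si](C(C)C)(C(C)C)C(C)C)c1 | intermediate
3 | (E)-4-methoxypent-3-en-2-one | CC(=O)/C=C(\C)OC | starting material
4 | (E)-4-methoxy-2-(trimethylsilyloxy)penta-1,3-diene | C=C(O[Si](C)(C)C)/C=C(\C)OC | intermediate
5 | (S,E)-1-[3,5-bis(triisopropylsilyloxy)phenyl]-5-methoxy-1-(trimethylsilyloxy)hex-4-en-3-one | CO/C(C)=C/C(=O)C[C@@H](c1cc(O[Si](C(C)C)(C(C)C)C(C)C)cc(O[Si](C(C)C)(C(C)C)C(C)C)c1)O[Si](C)(C)C | intermediate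
6 | (S)-2-[3,5-bis(triisopropylsilyloxy)phenyl]-6-methyl-2,3-dihydro-4H-pyran-4-one | CC1=CC(=O)C[C@@H](c2cc(O[Si](C(C)C)(C(C)C)C(C)C)cc(O[Si](C(C)C)(C(C)C)C(C)C)c2)O1 | intermediate
7 | dimethyl malonate | COC(=O)CC(=O)OC | starting material
8 | geranyl bromide | CC(C)=CCC/C(C)=C/CBr | starting material
9 | dimethyl 2-[(2E)-3,7-dimethylocta-2,6-dien-1-yl]malonate | COC(=O)C(C/C=C(\C)CCC=C(C)C)C(=O)OC | intermediate
10 | potassium 2-(methoxycarbonyl)-(4E)-5,9-dimethyldeca-4,8-dienoate (racemic) | COC(=O)C(C/C=C(\C)CCC=C(C)C)C(=O)[O-].[K+] | intermediate
11 | methyl (4E)-2-(chlorocarbonyl)-5,9-dimethyldeca-4,8-dienoate (racemic) | COC(=O)C(C/C=C(\C)CCC=C(C)C)C(Cl)=O | intermediate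
12 | methyl (4E)-2-{2-[(6S)-6-[3,5-bis(triisopropylsilyloxy)phenyl]-4-oxo-5,6-dihydro-4H-pyran-2-yl]acetyl}-5,9-dimethyldeca-4,8-dienoate | COC(=O)C(C/C=C(\C)CCC=C(C)C)C(=O)CC1=CC(=O)C[C@@H](c2cc(O[Si](C(C)C)(C(C)C)C(C)C)cc(O[Si](C(C)C)(C(C)C)C(C)C)c2)O1 | intermediate
13 | (2S)-2-[3,5-bis(triisopropylsilyloxy)phenyl]-6-[(2E)-3,7-dimethylocta-2,6-dien-1-yl]-5,7-dihydroxy-2,3-dihydro-4H-chromen-4-one | CC(C)=CCC/C(C)=C/Cc1c(O)cc2c(c1O)C(=O)C[C@@H](c1cc(O[Si](C(C)C)(C(C)C)C(C)C)cc(O[Si](C(C)C)(C(C)C)C(C)C)c1)O2 | intermediate
14 | schizolaenone C | CC(C)=CCC/C(C)=C/Cc1c(O)cc2c(c1O)C(=O)C[C@@H](c1cc(O)cc(O)c1)O2 | target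

## Step count and least certain steps

Total: 8 steps. Longest linear sequence: 5 steps (1 → 2 → 6 → 12 → 13 → 14, steps 1, 3, 6, 7 and 8). The malonate branch (steps 4, 5, 6, 7 and 8) is equally long.

**Step 7 (key step).** Two things may go wrong. The mono-anion may stay on the β-keto ester side, so that ring closure is slow and methoxide-induced retro-Claisen cleavage of the chain competes. Alternatively, the phenoxide form of the product may lose C2 configuration by retro-oxa-Michael opening on prolonged exposure to base. The fallback sets out from 12 and returns at 13 with no base at all. Compound 12 is heated in mesitylene at 160 °C over 4 Å sieves, so that its enol form loses methanol to give the acylketene F1. Enolisation of the C7 ketone towards C8 makes F1 a dienylketene, which closes the C4a–C5 bond by 6π-electrocyclisation and tautomerises to 13.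

**Step 6.** Deprotonation may occur at C3 and not at the methyl group, which would lead to C3-acylation or to opening of the pyranone by β-elimination; O-acylation of the dienolate is a further risk. The fallback sets out from 6 and returns at 12. Soft enolisation of 6 with Me3SiOTf and Et3N gives the isolable silyl dienol ether (S)-2-[3,5-bis(triisopropylsilyloxy)phenyl]-6-methylene-4-(trimethylsilyloxy)-3,6-dihydro-2H-pyran F2, whose constitution is checked before use. MeLi then releases the lithium dienolate regiospecifically, and acylation with 11 gives 12.

**Step 3.** Facial selectivity may be poor with the two bulky meta substituents, the sense of induction is assigned by analogy only, and the fully substituted diene terminus may close sluggishly. The fallback sets out from 2 and returns at 6 by a different principle of stereocontrol. The D-proline-catalysed aldol addition of acetone to 2 (enamine catalysis; L-proline is known to give the R aldols of aromatic aldehydes, so D-proline is used) gives (S)-4-[3,5-bis(triisopropylsilyloxy)phenyl]-4-hydroxybutan-2-one F3. Condensation of its methyl ketone with N,N-dimethylacetamide dimethyl acetal gives the enaminone F4, which cyclises through the hydroxyl group with loss of dimethylamine to 6.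

**Step 5.** Saponification may run on to the diacid, which decarboxylates, or may stop short. The fallback sets out from 8 and returns at 10. The dianion of methyl hydrogen malonate (2 equiv LiN(iPr)2, THF, −78 → 0 °C) is alkylated with 8 to give the half-acid 2-(methoxycarbonyl)-(4E)-5,9-dimethyldeca-4,8-dienoic acid F5, which is neutralised with KHCO3 to 10.

## Further compounds

F1 | step 7 | (S)-acylketene: 2-[(2E)-3,7-dimethylocta-2,6-dien-1-yl]-4-{6-[3,5-bis(triisopropylsilyloxy)phenyl]-4-oxo-5,6-dihydro-4H-pyran-2-yl}buta-1-ene-1,3-dione | O=C=C(C/C=C(\C)CCC=C(C)C)C(=O)CC1=CC(=O)C[C@@H](c2cc(O[Si](C(C)C)(C(C)C)C(C)C)cc(O[Si](C(C)C)(C(C)C)C(C)C)c2)O1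
F2 | step 6 | (S)-2-[3,5-bis(triisopropylsilyloxy)phenyl]-6-methylene-4-(trimethylsilyloxy)-3,6-dihydro-2H-pyran | C=C1C=C(O[Si](C)(C)C)C[C@@H](c2cc(O[Si](C(C)C)(C(C)C)C(C)C)cc(O[Si](C(C)C)(C(C)C)C(C)C)c2)O1
F3 | step 3 | (S)-4-[3,5-bis(triisopropylsilyloxy)phenyl]-4-hydroxybutan-2-one | CC(=O)C[C@H](O)c1cc(O[Si](C(C)C)(C(C)C)C(C)C)cc(O[Si](C(C)C)(C(C)C)C(C)C)c1
F4 | step 3 | (S,E)-1-[3,5-bis(triisopropylsilyloxy)phenyl]-5-(dimethylamino)-1-hydroxyhex-4-en-3-one | CN(C)/C(C)=C/C(=O)C[C@H](O)c1cc(O[Si](C(C)C)(C(C)C)C(C)C)cc(O[Si](C(C)C)(C(C)C)C(C)C)c1
F5 | step 5 | 2-(methoxycarbonyl)-(4E)-5,9-dimethyldeca-4,8-dienoic acid (racemic) | COC(=O)C(C/C=C(\C)CCC=C(C)C)C(=O)O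
A1 | alternative 1 | 1-{3-[(2E)-3,7-dimethylocta-2,6-dien-1-yl]-2,4,6-trihydroxyphenyl}ethan-1-one | CC(=O)c1c(O)cc(O)c(C/C=C(\C)CCC=C(C)C)c1O
A2 | alternative 1 | (E)-3-[3,5-bis(triisopropylsilyloxy)phenyl]-1-{3-[(2E)-3,7-dimethylocta-2,6-dien-1-yl]-2,4,6-trihydroxyphenyl}prop-2-en-1-one | CC(C)=CCC/C(C)=C/Cc1c(O)cc(O)c(C(=O)/C=C/c2cc(O[Si](C(C)C)(C(C)C)C(C)C)cc(O[Si](C(C)C)(C(C)C)C(C)C)c2)c1O
A3 | alternative 2 | 6-[(2E)-3,7-dimethylocta-2,6-dien-1-yl]-5,7-bis(methoxymethoxy)-4H-chromen-4-one | CC(C)=CCC/C(C)=C/Cc1c(OCOC)cc2occc(=O)c2c1OCOC
A4 | alternative 2 | [3,5-bis(triisopropylsilyloxy)phenyl]boronic acid | OB(O)c1cc(O[Si](C(C)C)(C(C)C)C(C)C)cc(O[Si](C(C)C)(C(C)C)C(C)C)c1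
A5 | alternative 3 | (2S)-2-[3,5-bis(triisopropylsilyloxy)phenyl]-5-{[(2E)-3,7-dimethylocta-2,6-dien-1-yl]oxy}-7-(methoxymethoxy)-2,3-dihydro-4H-chromen-4-one | CC(C)=CCC/C(C)=C/COc1cc(OCOC)cc2c1C(=O)C[C@@H](c1cc(O[Si](C(C)C)(C(C)C)C(C)C)cc(O[Si](C(C)C)(C(C)C)C(C)C)c1)O2
A6 | alternative 3 | (2S)-2-[3,5-bis(triisopropylsilyloxy)phenyl]-8-[(2E)-3,7-dimethylocta-2,6-dien-1-yl]-5-hydroxy-7-(methoxymethoxy)-2,3-dihydro-4H-chromen-4-one | CC(C)=CCC/C(C)=C/Cc1c(OCOC)cc(O)c2c1O[C@H](c1cc(O[Si](C(C)C)(C(C)C)C(C)C)cc(O[Si](C(C)C)(C(C)C)C(C)C)c1)CC2=O
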